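Ring A is the 4-hydroxy-3,5-dimethoxyphenyl ring (C1 carries the chain), ring B is the aryl ether ring, and C7–C8–C9 is the propane chain.
- Feature used: C7 is a single carbinol carbon between C1 of ring A and the aryloxy-bearing C8, so it can be inserted into a C8–B bond as a dichloromethyl carbenoid and then arylated on boron.
- Retrosynthesis: remove the O-benzyl groups; return the C7–O bond and the terminal C–O bond of the propanol chain to C–B bonds; cut C1–C7 and C7–C8 together; cut C8–O(ring B) to an aryloxide and an α-chloro boronate; cut C8–C9 to a (benzyloxymethyl)boronate.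
- Forward: the chain grows on boron in the order C9, C8, C7; ring B is attached at C8 as its aryloxide and ring A at C7 as its Grignard reagent; no ring is formed.
- Stereochemistry: one (S,S)-1,2-dicyclohexylethane-1,2-diol on boron directs both chloride-selective migrations; each displacement inverts and the C–B oxidation retains, which leads to (7R,8R), threo.

Key step: step 8

Remark: the (S,S)-diol is taken to direct the chloride-selective migration in the sense established for C2-symmetric diol boronates, giving the (αR)-chloride whenever the ranking at the new carbon is Cl > C > B > H.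

Remark: dichloromethyllithium does not survive above about −90 °C, so step 3 is described once and is run afresh immediately before each of the two steps that consume compound 8 (steps 4 and 8).

Step 1
Reactants: 1 benzyl alcohol; 2 2-(bromomethyl)-4,4,5,5-tetramethyl-1,3,2-dioxaborolane
Product: 4 2-[(benzyloxy)methyl]-4,4,5,5-tetramethyl-1,3,2-dioxaborolane, via sodium benzyl oxide 3 (not isolated)
Conditions: NaH (1.0 equiv), THF, 0 °C; then 2, THF/DMSO, 0 °C to rt
Reagents that add atoms: none
Why: Alkoxide substitution of an α-bromo boronic ester, in which the benzyl oxide binds boron and shifts from boron to carbon with loss of bromide (1,2-metallate rearrangement), is the standard entry to alkoxymethyl boronates.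

Step 2
Reactants: 4 2-[(benzyloxy)methyl]-4,4,5,5-tetramethyl-1,3,2-dioxaborolane; 5 (1S,2S)-1,2-dicyclohexylethane-1,2-diol
Product: 6 (4S,5S)-2-[(benzyloxy)methyl]-4,5-dicyclohexyl-1,3,2-dioxaborolane
Conditions: Et2O/H2O (two phases), rt; repeated H2O washes; MgSO4
Reagents that add atoms: none
Why: Boronic ester transesterification should be pulled to the chiral ester because pinacol is washed into water while the lipophilic dicyclohexyl diol ester stays in ether; no stereocentre is formed.

Step 3
Reactants: 7 dichloromethane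
Product: 8 dichloromethyllithium (THF solution at −100 °C, used at once)
Conditions: n-BuLi (hexanes), THF, −100 °C (internal), 15 min
Reagents that add atoms: n-butyllithium, [Li]CCCC
Why: Deprotonation of dichloromethane by n-butyllithium at −100 °C is the standard preparation of this carbenoid, which is stable enough at that temperature to be pre-formed before a boronic ester is added.

Step 4
Reactants: 6 (4S,5S)-2-[(benzyloxy)methyl]-4,5-dicyclohexyl-1,3,2-dioxaborolane; 8 dichloromethyllithium
Product: 9 (4S,5S)-2-[(1R)-2-(benzyloxy)-1-chloroethyl]-4,5-dicyclohexyl-1,3,2-dioxaborolane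
Conditions: 8 (1.2 equiv, THF, −100 °C), add 6 in THF; ZnCl2 (THF), −100 °C to rt
Reagents that add atoms: none
Why: In this Matteson asymmetric homologation the borate from 6 and 8 rearranges under ZnCl2 with migration of the benzyloxymethyl carbon and loss of the chloride selected by the C2-symmetric (S,S)-diol, which sets C8 as the (1R)-chloride under reagent control.

Step 5
Reactants: 9 (4S,5S)-2-[(1R)-2-(benzyloxy)-1-chloroethyl]-4,5-dicyclohexyl-1,3,2-dioxaborolane; 10 4-allyl-2,6-dimethoxyphenol
Product: 12 (4S,5S)-2-[(1S)-1-(4-allyl-2,6-dimethoxyphenoxy)-2-(benzyloxy)ethyl]-4,5-dicyclohexyl-1,3,2-dioxaborolane, via sodium 4-allyl-2,6-dimethoxyphenoxide 11 (not isolated)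
Conditions: 10 (1.2 equiv), NaH (1.1 equiv), THF, 0 °C; then 9, THF/DMSO, rt
Reagents that add atoms: none
Why: Substitution of an α-chloro boronic ester by an oxygen nucleophile runs through the borate, the aryloxide shifting from boron to carbon with inversion as in the established benzyl oxide displacements on this chloride, so C8 should become (1S) with its C–O bond to ring B in place; the allyl group serves as a latent 3-hydroxypropyl chain.

Step 6
Reactants: 13 4-bromo-2,6-dimethoxyphenol
Product: 14 2-(benzyloxy)-5-bromo-1,3-dimethoxybenzene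
Conditions: BnBr, K2CO3, DMF, 60 °C
Reagents that add atoms: benzyl bromide, BrCc1ccccc1
Why: Williamson ether synthesis with a reactive benzylic bromide masks the phenol of ring A, which must not be free during magnesium insertion.

Step 7
Reactants: 14 2-(benzyloxy)-5-bromo-1,3-dimethoxybenzene
Product: 15 [4-(benzyloxy)-3,5-dimethoxyphenyl]magnesium bromide (THF solution, titrated and used directly)
Conditions: Mg turnings, I2 (cat.), THF, 40 °C to rt
Reagents that add atoms: magnesium, [Mg]
Why: Grignard reagent formation by magnesium insertion into an electron-rich aryl bromide is routine, and the benzyl and methyl ethers are inert to it.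

Step 8
Reactants: 12 (4S,5S)-2-[(1S)-1-(4-allyl-2,6-dimethoxyphenoxy)-2-(benzyloxy)ethyl]-4,5-dicyclohexyl-1,3,2-dioxaborolane; 8 dichloromethyllithium; 15 [4-(benzyloxy)-3,5-dimethoxyphenyl]magnesium bromide
Product: 17 (4S,5S)-2-[(1R,2S)-2-(4-allyl-2,6-dimethoxyphenoxy)-3-(benzyloxy)-1-[4-(benzyloxy)-3,5-dimethoxyphenyl]propyl]-4,5-dicyclohexyl-1,3,2-dioxaborolane (threo), via (1R,2R)-1-chloropropylboronate 16 (not isolated)
Conditions: 8 (1.3 equiv, THF, −100 °C), add 12 in THF; ZnCl2 (1 equiv, THF), −100 °C to rt, 16 h; then −78 °C, 15 (3 equiv, in excess over ZnCl2), −78 °C to rt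
Reagents that add atoms: none
Why: Dichloromethyllithium 8 adds to the boron of 12, and ZnCl2 then promotes 1,2-migration of C8 from boron to the carbenoid carbon with retention at C8 and loss of one of the two diastereotopic chlorides, which forms the C7–C8 bond and gives chloride 16. The aryl Grignard reagent 15 forms a second borate, from which the aryl group shifts from boron to C7 with inversion and expulsion of chloride, forming the C1–C7 bond. The reaction type is the Matteson asymmetric homologation of a chiral diol boronic ester followed by Grignard substitution of the α-chloro boronic ester, here on a β-aryloxy boronate; no ring is closed. The new stereocentre C7 is set under reagent control by the (S,S)-diol on boron, which selects the chloride that leaves in the first migration, and the stereospecific inversion in the second migration places the aryl group so that C7 will be threo to the C8 aryloxy group once oxygen replaces boron with retention. The step needs both migrations to be faster than β-elimination of the C8 aryloxide from the borates, and needs 16 not to epimerize by chloride exchange; low temperature, binding of chloride by ZnCl2, the poorer leaving ability of the electron-rich 2,6-dimethoxyaryloxide compared with chloride, and the excess of 15 should secure this.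

Step 9
Reactants: 17 (4S,5S)-2-[(1R,2S)-2-(4-allyl-2,6-dimethoxyphenoxy)-3-(benzyloxy)-1-[4-(benzyloxy)-3,5-dimethoxyphenyl]propyl]-4,5-dicyclohexyl-1,3,2-dioxaborolane
Product: 19 (1R,2R)-3-(benzyloxy)-1-[4-(benzyloxy)-3,5-dimethoxyphenyl]-2-[4-(3-hydroxypropyl)-2,6-dimethoxyphenoxy]propan-1-ol, via B-alkyl-9-borabicyclo[3.3.1]nonane 18 (not isolated)
Conditions: 9-BBN (1.5 equiv), THF, 0 °C to rt; then 3 M NaOH, 30% H2O2, 0 °C to rt
Reagents that add atoms: hydrogen peroxide, OO
Why: Brown hydroboration places boron on the terminal carbon of the allyl group while the boronic ester is inert to 9-BBN, and alkaline hydrogen peroxide then oxidizes both C–B bonds by 1,2-shift from boron to oxygen with retention, so C7 should become the (R)-carbinol threo to C8.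

Step 10
Reactants: 19 (1R,2R)-3-(benzyloxy)-1-[4-(benzyloxy)-3,5-dimethoxyphenyl]-2-[4-(3-hydroxypropyl)-2,6-dimethoxyphenoxy]propan-1-ol
Product: 20 (1R,2R)-1-(4-hydroxy-3,5-dimethoxyphenyl)-2-[4-(3-hydroxypropyl)-2,6-dimethoxyphenoxy]propane-1,3-diol
Conditions: H2 (1 atm), 10% Pd/C, EtOAc/EtOH, rt
Reagents that add atoms: none
Why: Catalytic hydrogenolysis of the phenolic and the primary benzyl ether under neutral conditions should leave the C7 benzylic alcohol, the alkyl aryl ether and both stereocentres untouched.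

Compound list
1 | benzyl alcohol | OCc1ccccc1 | starting material
2 | 2-(bromomethyl)-4,4,5,5-tetramethyl-1,3,2-dioxaborolane | BrCB1OC(C)(C)C(C)(C)O1 | starting material
3 | sodium benzyl oxide | [Na+].[O-]Cc1ccccc1 | intermediate
4 | 2-[(benzyloxy)methyl]-4,4,5,5-tetramethyl-1,3,2-dioxaborolane | CC1(C)OB(COCc2ccccc2)OC1(C)C | intermediate
5 | (1S,2S)-1,2-dicyclohexylethane-1,2-diol | O[C@@H](C1CCCCC1)[C@@H](O)C1CCCCC1 | starting material
6 | (4S,5S)-2-[(benzyloxy)methyl]-4,5-dicyclohexyl-1,3,2-dioxaborolane | B1(O[C@@H](C2CCCCC2)[C@H](C2CCCCC2)O1)COCc1ccccc1 | intermediate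
7 | dichloromethane | ClCCl | starting material
8 | dichloromethyllithium | [Li]C(Cl)Cl | intermediate
9 | (4S,5S)-2-[(1R)-2-(benzyloxy)-1-chloroethyl]-4,5-dicyclohexyl-1,3,2-dioxaborolane | B1(O[C@@H](C2CCCCC2)[C@H](C2CCCCC2)O1)[C@@H](Cl)COCc1ccccc1 | intermediate
10 | 4-allyl-2,6-dimethoxyphenol | C=CCc1cc(OC)c(O)c(OC)c1 | starting material
11 | sodium 4-allyl-2,6-dimethoxyphenoxide | [Na+].[O-]c1c(OC)cc(CC=C)cc1OC | intermediate
12 | (4S,5S)-2-[(1S)-1-(4-allyl-2,6-dimethoxyphenoxy)-2-(benzyloxy)ethyl]-4,5-dicyclohexyl-1,3,2-dioxaborolane | B1(O[C@@H](C2CCCCC2)[C@H](C2CCCCC2)O1)[C@@H](COCc1ccccc1)Oc1c(OC)cc(CC=C)cc1OC | intermediate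
13 | 4-bromo-2,6-dimethoxyphenol | COc1cc(Br)cc(OC)c1O | starting material
14 | 2-(benzyloxy)-5-bromo-1,3-dimethoxybenzene | COc1cc(Br)cc(OC)c1OCc1ccccc1 | intermediate
15 | [4-(benzyloxy)-3,5-dimethoxyphenyl]magnesium bromide | COc1cc([Mg]Br)cc(OC)c1OCc1ccccc1 | intermediate
16 | (4S,5S)-2-[(1R,2R)-2-(4-allyl-2,6-dimethoxyphenoxy)-3-(benzyloxy)-1-chloropropyl]-4,5-dicyclohexyl-1,3,2-dioxaborolane | B1(O[C@@H](C2CCCCC2)[C@H](C2CCCCC2)O1)[C@@H](Cl)[C@@H](COCc1ccccc1)Oc1c(OC)cc(CC=C)cc1OC | intermediate
17 | (4S,5S)-2-[(1R,2S)-2-(4-allyl-2,6-dimethoxyphenoxy)-3-(benzyloxy)-1-[4-(benzyloxy)-3,5-dimethoxyphenyl]propyl]-4,5-dicyclohexyl-1,3,2-dioxaborolane | B1(O[C@@H](C2CCCCC2)[C@H](C2CCCCC2)O1)[C@H](c1cc(OC)c(OCc2ccccc2)c(OC)c1)[C@@H](COCc1ccccc1)Oc1c(OC)cc(CC=C)cc1OC | intermediate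
18 | (4S,5S)-2-[(1R,2S)-3-(benzyloxy)-1-[4-(benzyloxy)-3,5-dimethoxyphenyl]-2-{4-[3-(9-borabicyclo[3.3.1]nonan-9-yl)propyl]-2,6-dimethoxyphenoxy}propyl]-4,5-dicyclohexyl-1,3,2-dioxaborolane | B1(O[C@@H](C2CCCCC2)[C@H](C2CCCCC2)O1)[C@H](c1cc(OC)c(OCc2ccccc2)c(OC)c1)[C@@H](COCc1ccccc1)Oc1c(OC)cc(CCCB2C3CCCC2CCC3)cc1OC | intermediate
19 | (1R,2R)-3-(benzyloxy)-1-[4-(benzyloxy)-3,5-dimethoxyphenyl]-2-[4-(3-hydroxypropyl)-2,6-dimethoxyphenoxy]propan-1-ol | O[C@H](c1cc(OC)c(OCc2ccccc2)c(OC)c1)[C@@H](COCc1ccccc1)Oc1c(OC)cc(CCCO)cc1OC | intermediate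
20 | (1R,2R)-1-(4-hydroxy-3,5-dimethoxyphenyl)-2-[4-(3-hydroxypropyl)-2,6-dimethoxyphenoxy]propane-1,3-diol | COc1cc([C@@H](O)[C@@H](CO)Oc2c(OC)cc(CCCO)cc2OC)cc(OC)c1O | target

Total step count: 10. Longest linear sequence: 7 steps (steps 1, 2, 4, 5, 8, 9, 10). The carbenoid preparation (step 3) feeds steps 4 and 8, and the ring A branch (steps 6 and 7) joins at step 8.

Steps most likely to fail

Step 8. The borates formed from 12 or 16 may lose the C8 aryloxide by β-elimination faster than they rearrange, and 16 may epimerize at C7 by chloride exchange before arylation. The fallback leaves the boron route, sets out from compound 10 and comes back to the route at compound 20. Phenol 10 is O-alkylated with sodium chloroacetate (NaOH, H2O, reflux, then acid) to (4-allyl-2,6-dimethoxyphenoxy)acetic acid F1. The acid is activated with pivaloyl chloride (Et3N, LiCl, THF) and joined to (S)-4-benzyl-1,3-oxazolidin-2-one to give (4S)-3-[(4-allyl-2,6-dimethoxyphenoxy)acetyl]-4-benzyl-1,3-oxazolidin-2-one F2. Its dibutylboron enolate (Bu2BOTf, i-Pr2NEt, CH2Cl2, −78 °C) adds to commercial 4-(benzyloxy)-3,5-dimethoxybenzaldehyde in an Evans syn aldol reaction, which should give (4S)-3-[(2S,3R)-2-(4-allyl-2,6-dimethoxyphenoxy)-3-[4-(benzyloxy)-3,5-dimethoxyphenyl]-3-hydroxypropanoyl]-4-benzyl-1,3-oxazolidin-2-one F3 with both stereocentres set by the auxiliary. Reductive removal of the auxiliary (LiBH4, THF/MeOH, 0 °C) gives (1R,2R)-2-(4-allyl-2,6-dimethoxyphenoxy)-1-[4-(benzyloxy)-3,5-dimethoxyphenyl]propane-1,3-diol F4. Hydroboration and oxidation of the allyl group (excess 9-BBN, then NaOH/H2O2) gives (1R,2R)-1-[4-(benzyloxy)-3,5-dimethoxyphenyl]-2-[4-(3-hydroxypropyl)-2,6-dimethoxyphenoxy]propane-1,3-diol F5, and hydrogenolysis (H2, 10% Pd/C) gives 20.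

Step 5. The hindered, weakly basic 2,6-dimethoxyphenoxide may bind boron and migrate so slowly that chloride exchange epimerizes 9 or the borate loses benzyl oxide by β-elimination. The fallback sets out from compound 6 and comes back at compound 12 with a more reactive leaving group. Homologation of 6 with dibromomethyllithium made in the flask (CH2Br2, LiN(i-Pr)2, THF, −78 °C, then ZnCl2, to rt) gives (4S,5S)-2-[(1R)-2-(benzyloxy)-1-bromoethyl]-4,5-dicyclohexyl-1,3,2-dioxaborolane F6. The bromide should be displaced by aryloxide 11 with inversion at lower temperature (THF, 0 °C to rt) to give 12.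

Step 9. The peroxyborate at C7 may fragment by loss of the β-aryloxide instead of migrating, or the oxidation may stay incomplete when two unlike C–B bonds are oxidized in one operation. The fallback sets out from compound 17 and comes back at compound 19 by separating the two oxidations. Mild oxidation of the benzylic boronate alone (NaBO3·4H2O, THF/H2O, rt) gives (1R,2R)-2-(4-allyl-2,6-dimethoxyphenoxy)-3-(benzyloxy)-1-[4-(benzyloxy)-3,5-dimethoxyphenyl]propan-1-ol F7. Hydroboration of its allyl group (9-BBN, 2.5 equiv, THF) and the usual NaOH/H2O2 work-up then give 19.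

Further compounds
F1 | step 8 | (4-allyl-2,6-dimethoxyphenoxy)acetic acid | OC(=O)COc1c(OC)cc(CC=C)cc1OC
F2 | step 8 | (4S)-3-[(4-allyl-2,6-dimethoxyphenoxy)acetyl]-4-benzyl-1,3-oxazolidin-2-one | O=C(COc1c(OC)cc(CC=C)cc1OC)N1[C@@H](Cc2ccccc2)COC1=O
F3 | step 8 | (4S)-3-[(2S,3R)-2-(4-allyl-2,6-dimethoxyphenoxy)-3-[4-(benzyloxy)-3,5-dimethoxyphenyl]-3-hydroxypropanoyl]-4-benzyl-1,3-oxazolidin-2-one | O[C@H](c1cc(OC)c(OCc2ccccc2)c(OC)c1)[C@@H](C(=O)N1[C@@H](Cc2ccccc2)COC1=O)Oc1c(OC)cc(CC=C)cc1OC
F4 | step 8 | (1R,2R)-2-(4-allyl-2,6-dimethoxyphenoxy)-1-[4-(benzyloxy)-3,5-dimethoxyphenyl]propane-1,3-diol | O[C@H](c1cc(OC)c(OCc2ccccc2)c(OC)c1)[C@@H](CO)Oc1c(OC)cc(CC=C)cc1OC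
F5 | step 8 | (1R,2R)-1-[4-(benzyloxy)-3,5-dimethoxyphenyl]-2-[4-(3-hydroxypropyl)-2,6-dimethoxyphenoxy]propane-1,3-diol | O[C@H](c1cc(OC)c(OCc2ccccc2)c(OC)c1)[C@@H](CO)Oc1c(OC)cc(CCCO)cc1OC
F6 | step 5 | (4S,5S)-2-[(1R)-2-(benzyloxy)-1-bromoethyl]-4,5-dicyclohexyl-1,3,2-dioxaborolane | B1(O[C@@H](C2CCCCC2)[C@H](C2CCCCC2)O1)[C@@H](Br)COCc1ccccc1
F7 | step 9 | (1R,2R)-2-(4-allyl-2,6-dimethoxyphenoxy)-3-(benzyloxy)-1-[4-(benzyloxy)-3,5-dimethoxyphenyl]propan-1-ol | O[C@H](c1cc(OC)c(OCc2ccccc2)c(OC)c1)[C@@H](COCc1ccccc1)Oc1c(OC)cc(CC=C)cc1OC
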